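**Retrosynthetic overview**
1. The target tetramer comes from its hexadeca-O-TBS ether by global desilylation in the last step.
2. Each C4–C8 bond is cut to a C4 benzylic radical (from trivalent-titanium homolysis of a cis-3,4-epoxyflavan) and a C8 aryl bromide joined under nickel catalysis. This is done three times from the bottom unit upward, with a C8 bromination between couplings; each coupling sets C4 (4β) and frees the 3-OH.
3. The epoxide (source of the three upper units) and the bottom unit (its hydrogenolysis product) both come from one (S)-flav-3-ene; bromohydrin closure relays C2 to C3 (2,3-cis).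
4. The flav-3-ene comes from enantioselective addition of a ring B aryl boronate to a ring A/ring C chromene acetal made from a coumarin.
5. Ring order: ring A (resorcinol, C–H borylation/oxidation), then ring C (coumarin from ethyl propiolate), then ring B attached at C2 (catechol, C–H borylation), then the interflavan bonds.

Assumption and abbreviations: α/β follow flavan-3-ol usage (the 2-aryl group of a 2R unit is α; 4β is trans to the 3-OH of the same unit). TBS = tert-butyldimethylsilyl, TBSO = its ether; dtbpy = 4,4′-di-tert-butyl-2,2′-bipyridine; cod = 1,5-cyclooctadiene; dme = 1,2-dimethoxyethane; HBpin = pinacolborane. The route is a paper design and has not been run.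

**Route**

Step 1
Reactants: 1 resorcinol
Product: 2 1,3-bis(TBSO)benzene
Conditions: TBSCl (2.2 equiv), imidazole, DMF, 25 °C
Reagents that add atoms: tert-butyldimethylsilyl chloride, CC(C)(C)[Si](C)(C)Cl
Why: Imidazole-promoted silyl ether formation on both phenols; silyl groups (unlike benzyl groups) carry no arene C–H bonds that would compete in the next step.

Step 2
Reactants: 2 1,3-bis(TBSO)benzene
Product: 4 3,5-bis(TBSO)phenol, via aryl pinacol boronate 3 (not isolated)
Conditions: [Ir(OMe)(cod)]2 (1.5 mol%), dtbpy (3 mol%), HBpin (1.5 equiv), cyclohexane, 60 °C; then KHSO5 (Oxone), acetone/H2O, 25 °C, 10 min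
Reagents that add atoms: potassium peroxymonosulfate KHSO5, [K+].[O-]S(=O)(=O)OO
Why: Sterically controlled iridium-catalysed aromatic C–H borylation reaches only C5 (the one C–H not ortho to a substituent), and one-pot oxidation of the boronate gives the third ring A oxygen meta to the other two.

Step 3
Reactants: 4 3,5-bis(TBSO)phenol; 5 ethyl propiolate
Product: 6 5,7-bis(TBSO)-2H-chromen-2-one (coumarin)
Conditions: 5 (2 equiv), Pd(OAc)2 (5 mol%), NaOAc, HCO2H, 25 °C
Reagents that add atoms: none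
Why: Palladium-catalysed phenol–alkynoate coupling (hydroarylation then lactonisation, a Pechmann-type result) at either of the two equivalent ortho positions; aryl silyl ethers should tolerate buffered formic acid at room temperature.

Step 4
Reactants: 6 5,7-bis(TBSO)coumarin
Product: 8 2-ethoxy-5,7-bis(TBSO)-2H-chromene (racemic acetal), via lactol 7 (not isolated)
Conditions: i-Bu2AlH (1.1 equiv), CH2Cl2, −78 °C; then EtOH, PPTS (cat.), 25 °C
Reagents that add atoms: ethanol, CCO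
Why: Half-reduction of the lactone gives the lactol, which ionises in acidic ethanol to the 5,7-dioxygenated benzopyrylium ion and is trapped as the mixed acetal (lactone reduction then acetalisation).

Step 5
Reactants: 9 catechol
Product: 10 1,2-bis(TBSO)benzene
Conditions: TBSCl (2.2 equiv), imidazole, DMF, 25 °C
Reagents that add atoms: tert-butyldimethylsilyl chloride, CC(C)(C)[Si](C)(C)Cl
Why: Imidazole-promoted silyl ether formation, chosen for the same reason as in step 1.

Step 6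
Reactants: 10 1,2-bis(TBSO)benzene
Product: 12 [3,4-bis(TBSO)phenyl]boronic acid, via aryl pinacol boronate 11 (not isolated)
Conditions: [Ir(OMe)(cod)]2 (1.5 mol%), dtbpy (3 mol%), HBpin (1.5 equiv), cyclohexane, 60 °C; then NaIO4, NH4OAc, acetone/H2O, 25 °C
Reagents that add atoms: pinacolborane, CC1(C)OBOC1(C)C; water, O
Why: Iridium-catalysed C–H borylation goes to C4 (C4 and C5 are equivalent, C3 and C6 are blocked by the ortho silyloxy groups), and periodate cleavage of the pinacol ester frees the boronic acid.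

Step 7
Reactants: 8 2-ethoxy-5,7-bis(TBSO)-2H-chromene; 12 [3,4-bis(TBSO)phenyl]boronic acid
Product: 14 (2S)-5,7-bis(TBSO)-2-[3,4-bis(TBSO)phenyl]-2H-chromene (flav-3-ene; B ring α), via diethyl arylboronate 13 (not isolated)
Conditions: 12, EtOH, 4 Å MS, EtOAc, 25 °C; then 8, tartaric-acid-derived chiral hydroxy acid amide (10 mol%), Yb(OTf)3 (5 mol%), EtOAc, −40 → 4 °C
Reagents that add atoms: none
Why: Chiral Brønsted acid/Lewis acid-catalysed enantioselective addition of an aryl boronate to a chromene acetal: Yb(OTf)3 ionises 8 to the benzopyrylium ion and the tartaric-acid-derived ligand, exchanged onto boron, delivers the aryl group to one face of C2; the catalyst antipode (both are available) is chosen to give the 2S flavene, which has the spatial arrangement of (2R)-epicatechin.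

Step 8
Reactants: 14 (2S)-flav-3-ene
Product: 16 (2R,3R,4R)-3,4-epoxy-5,7-bis(TBSO)-2-[3,4-bis(TBSO)phenyl]chroman (epoxide oxygen cis to the 2-aryl group), via trans-bromohydrin 15 (not isolated)
Conditions: NBS (1.05 equiv), THF/H2O (4:1), −20 °C; crude extract, then DBU (1.5 equiv), CH2Cl2, 0 °C; used at once
Reagents that add atoms: water, O
Why: Halohydrin formation then intramolecular Williamson closure: Br+ adds to C3 anti to the 2-aryl group, water takes the C4 benzylic cation anti to bromine, and the C4 alkoxide displaces bromide with inversion at C3, so the C3–O bond ends up cis to the aryl group (epicatechin C3 relayed from C2).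

Step 9
Reactants: 16 cis-epoxide
Product: 17 (2R,3R)-5,7-bis(TBSO)-2-[3,4-bis(TBSO)phenyl]chroman-3-ol (5,7,3′,4′-tetra-O-TBS-(−)-epicatechin)
Conditions: H2 (1 atm), Pd/C (5 mol%), EtOAc, Et3N (1 vol%), 0 → 25 °C
Reagents that add atoms: none
Why: Hydrogenolysis of the benzylic C4–O bond of the epoxide leaves the 3α-OH in place and gives the 2,3-cis flavan-3-ol; silyl ethers are inert to hydrogen.

Step 10
Reactants: 17 tetra-O-TBS-epicatechin
Product: 18 (2R,3R)-8-bromo-5,7-bis(TBSO)-2-[3,4-bis(TBSO)phenyl]chroman-3-ol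
Conditions: NBS (1.0 equiv), CH2Cl2, −78 → −40 °C
Reagents that add atoms: N-bromosuccinimide, O=C1CCC(=O)N1Br
Why: Electrophilic aromatic bromination goes to C8, the most accessible nucleophilic position of ring A, because C6 lies between two bulky silyloxy groups.

Step 11
Reactants: 16 cis-epoxide; 18 8-bromo-tetra-O-TBS-epicatechin
Product: 19 octa-O-TBS epicatechin dimer [tetra-O-TBS-epicatechin-(4β→8)-tetra-O-TBS-epicatechin; both 3-OH free]
Conditions: NiCl2(dme) (10 mol%), 2,2′-bipyridine (10 mol%), Cp2TiCl2 (20 mol%), Mn powder (3 equiv), Et3N·HCl (1.5 equiv), DMPU, 25 °C; 16 (1.5 equiv) added over 6 h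
Reagents that add atoms: none
Why: Proposed new method: the closest known reaction type is the nickel/titanocene co-catalysed reductive arylation of epoxides (radical cross-electrophile coupling), extended here to a doubly ortho-substituted, electron-rich aryl bromide and a flavan 3,4-epoxide; Cp2TiCl (trivalent titanium, from Cp2TiCl2 and Mn) homolyses the benzylic C4–O bond of 16 to a C4 radical with a 3α-titanoxy group, the aryl–nickel species from 18 captures it anti to that group and to the 2-aryl group, and reductive elimination gives the 4β–8 bond and, after protonation, the free 3-OH.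

Step 12
Reactants: 19 octa-O-TBS epicatechin dimer
Product: 20 8-bromo (top unit) derivative of 19
Conditions: NBS (1.0 equiv), CH2Cl2, −78 °C
Reagents that add atoms: N-bromosuccinimide, O=C1CCC(=O)N1Br
Why: Electrophilic aromatic bromination as in step 10: the top unit holds the only free C8, and every C6 lies between two silyloxy groups.

Step 13
Reactants: 16 cis-epoxide; 20 bromo dimer
Product: 21 dodeca-O-TBS epicatechin trimer [three tetra-O-TBS-epicatechin units joined (4β→8) twice]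
Conditions: NiCl2(dme) (10 mol%), 2,2′-bipyridine (10 mol%), Cp2TiCl2 (20 mol%), Mn powder (3 equiv), Et3N·HCl (1.5 equiv), DMPU, 25 °C; 16 (1.5 equiv) added over 6 h
Reagents that add atoms: none
Why: Proposed new method: the same extension of the nickel/titanocene co-catalysed reductive epoxide arylation as in step 11, in which trivalent titanium opens 16 to the C4 benzylic radical and the aryl–nickel species from 20 captures it anti to the 3α-titanoxy group to give the 4β linkage.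

Step 14
Reactants: 21 dodeca-O-TBS epicatechin trimer
Product: 22 8-bromo (top unit) derivative of 21
Conditions: NBS (1.0 equiv), CH2Cl2, −78 °C
Reagents that add atoms: N-bromosuccinimide, O=C1CCC(=O)N1Br
Why: Electrophilic aromatic bromination at the only free C8, as in step 12.

Step 15
Reactants: 16 cis-epoxide; 22 bromo trimer
Product: 23 hexadeca-O-TBS epicatechin tetramer [four tetra-O-TBS-epicatechin units joined (4β→8) three times]
Conditions: NiCl2(dme) (10 mol%), 2,2′-bipyridine (10 mol%), Cp2TiCl2 (20 mol%), Mn powder (3 equiv), Et3N·HCl (1.5 equiv), DMPU, 25 °C; 16 (2 equiv) added over 6 h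
Reagents that add atoms: none
Why: Proposed new method: the same extension of the nickel/titanocene co-catalysed reductive epoxide arylation as in step 11, in which the C4 radical from 16 is captured by the aryl–nickel species from 22 anti to the 3α-titanoxy group, setting the last C4 centre 4β.

Step 16
Reactants: 23 hexadeca-O-TBS epicatechin tetramer
Product: 24 the target, epicatechin-(4β→8)-epicatechin-(4β→8)-epicatechin-(4β→8)-epicatechin
Conditions: HF·pyridine (excess), pyridine/THF, 0 → 25 °C, argon; Sephadex LH-20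
Reagents that add atoms: none
Why: Fluoride cleavage of all sixteen aryl silyl ethers under weakly acidic, non-oxidising conditions that should spare the acid-labile interflavan bonds and the air-sensitive polyphenol; no stereocentre is touched.

**Compound list**

1 | resorcinol | Oc1cccc(O)c1 | starting material
2 | 1,3-bis(tert-butyldimethylsilyloxy)benzene | CC(C)(C)[Si](C)(C)Oc1cccc(O[Si](C)(C)C(C)(C)C)c1 | intermediate
3 | 2-[3,5-bis(TBSO)phenyl]-4,4,5,5-tetramethyl-1,3,2-dioxaborolane | CC(C)(C)[Si](C)(C)Oc1cc(O[Si](C)(C)C(C)(C)C)cc(c1)B1OC(C)(C)C(C)(C)O1 | intermediate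
4 | 3,5-bis(TBSO)phenol | CC(C)(C)[Si](C)(C)Oc1cc(O)cc(O[Si](C)(C)C(C)(C)C)c1 | intermediate
5 | ethyl propiolate | C#CC(=O)OCC | starting material
6 | 5,7-bis(TBSO)-2H-chromen-2-one | O=C1C=Cc2c(O[Si](C)(C)C(C)(C)C)cc(O[Si](C)(C)C(C)(C)C)cc2O1 | intermediate
7 | 5,7-bis(TBSO)-2H-chromen-2-ol (racemic lactol) | OC1C=Cc2c(O[Si](C)(C)C(C)(C)C)cc(O[Si](C)(C)C(C)(C)C)cc2O1 | intermediate
8 | 2-ethoxy-5,7-bis(TBSO)-2H-chromene (racemic) | CCOC1C=Cc2c(O[Si](C)(C)C(C)(C)C)cc(O[Si](C)(C)C(C)(C)C)cc2O1 | intermediate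
9 | catechol | Oc1ccccc1O | starting material
10 | 1,2-bis(TBSO)benzene | CC(C)(C)[Si](C)(C)Oc1ccccc1O[Si](C)(C)C(C)(C)C | intermediate
11 | 2-[3,4-bis(TBSO)phenyl]-4,4,5,5-tetramethyl-1,3,2-dioxaborolane | CC1(C)OB(OC1(C)C)c1ccc(O[Si](C)(C)C(C)(C)C)c(O[Si](C)(C)C(C)(C)C)c1 | intermediate
12 | [3,4-bis(TBSO)phenyl]boronic acid | OB(O)c1ccc(O[Si](C)(C)C(C)(C)C)c(O[Si](C)(C)C(C)(C)C)c1 | intermediate
13 | diethyl [3,4-bis(TBSO)phenyl]boronate | CCOB(OCC)c1ccc(O[Si](C)(C)C(C)(C)C)c(O[Si](C)(C)C(C)(C)C)c1 | intermediate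
14 | (2S)-5,7-bis(TBSO)-2-[3,4-bis(TBSO)phenyl]-2H-chromene | CC(C)(C)[Si](C)(C)Oc1cc(O[Si](C)(C)C(C)(C)C)c2c(c1)O[C@H](c1ccc(O[Si](C)(C)C(C)(C)C)c(O[Si](C)(C)C(C)(C)C)c1)C=C2 | intermediate
15 | (2R,3S,4R)-3-bromo-5,7-bis(TBSO)-2-[3,4-bis(TBSO)phenyl]chroman-4-ol (Br trans to aryl, OH trans to Br) | CC(C)(C)[Si](C)(C)Oc1cc(O[Si](C)(C)C(C)(C)C)c2c(c1)O[C@H](c1ccc(O[Si](C)(C)C(C)(C)C)c(O[Si](C)(C)C(C)(C)C)c1)[C@@H](Br)[C@@H]2O | intermediate
16 | (2R,3R,4R)-3,4-epoxy-5,7-bis(TBSO)-2-[3,4-bis(TBSO)phenyl]chroman (epoxide oxygen cis to the 2-aryl group) | CC(C)(C)[Si](C)(C)Oc1cc(O[Si](C)(C)C(C)(C)C)c2c(c1)O[C@H](c1ccc(O[Si](C)(C)C(C)(C)C)c(O[Si](C)(C)C(C)(C)C)c1)[C@@H]3O[C@H]23 | intermediate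
17 | (2R,3R)-5,7-bis(TBSO)-2-[3,4-bis(TBSO)phenyl]chroman-3-ol (tetra-O-TBS-(−)-epicatechin) | CC(C)(C)[Si](C)(C)Oc1cc(O[Si](C)(C)C(C)(C)C)c2c(c1)O[C@H](c1ccc(O[Si](C)(C)C(C)(C)C)c(O[Si](C)(C)C(C)(C)C)c1)[C@H](O)C2 | intermediate
18 | (2R,3R)-8-bromo-5,7-bis(TBSO)-2-[3,4-bis(TBSO)phenyl]chroman-3-ol | CC(C)(C)[Si](C)(C)Oc1cc(O[Si](C)(C)C(C)(C)C)c2c(c1Br)O[C@H](c1ccc(O[Si](C)(C)C(C)(C)C)c(O[Si](C)(C)C(C)(C)C)c1)[C@H](O)C2 | intermediate
19 | octa-O-TBS epicatechin dimer: tetra-O-TBS-epicatechin-(4β→8)-tetra-O-TBS-epicatechin, all C2 and C3 R, 3-OH groups free | CC(C)(C)[Si](C)(C)Oc1cc(O[Si](C)(C)C(C)(C)C)c2c(c1)O[C@H](c1ccc(O[Si](C)(C)C(C)(C)C)c(O[Si](C)(C)C(C)(C)C)c1)[C@H](O)[C@H]2c1c(O[Si](C)(C)C(C)(C)C)cc(O[Si](C)(C)C(C)(C)C)c2c1O[C@H](c1ccc(O[Si](C)(C)C(C)(C)C)c(O[Si](C)(C)C(C)(C)C)c1)[C@H](O)C2 | intermediate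
20 | 19 with bromine at C8 of the top unit | CC(C)(C)[Si](C)(C)Oc1cc(O[Si](C)(C)C(C)(C)C)c2c(c1Br)O[C@H](c1ccc(O[Si](C)(C)C(C)(C)C)c(O[Si](C)(C)C(C)(C)C)c1)[C@H](O)[C@H]2c1c(O[Si](C)(C)C(C)(C)C)cc(O[Si](C)(C)C(C)(C)C)c2c1O[C@H](c1ccc(O[Si](C)(C)C(C)(C)C)c(O[Si](C)(C)C(C)(C)C)c1)[C@H](O)C2 | intermediate
21 | dodeca-O-TBS epicatechin trimer: three tetra-O-TBS-epicatechin units, two (4β→8) bonds, 3-OH groups free | CC(C)(C)[Si](C)(C)Oc1cc(O[Si](C)(C)C(C)(C)C)c2c(c1)O[C@H](c1ccc(O[Si](C)(C)C(C)(C)C)c(O[Si](C)(C)C(C)(C)C)c1)[C@H](O)[C@H]2c1c(O[Si](C)(C)C(C)(C)C)cc(O[Si](C)(C)C(C)(C)C)c2c1O[C@H](c1ccc(O[Si](C)(C)C(C)(C)C)c(O[Si](C)(C)C(C)(C)C)c1)[C@H](O)[C@H]2c1c(O[Si](C)(C)C(C)(C)C)cc(O[Si](C)(C)C(C)(C)C)c2c1O[C@H](c1ccc(O[Si](C)(C)C(C)(C)C)c(O[Si](C)(C)C(C)(C)C)c1)[C@H](O)C2 | intermediate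
22 | 21 with bromine at C8 of the top unit | CC(C)(C)[Si](C)(C)Oc1cc(O[Si](C)(C)C(C)(C)C)c2c(c1Br)O[C@H](c1ccc(O[Si](C)(C)C(C)(C)C)c(O[Si](C)(C)C(C)(C)C)c1)[C@H](O)[C@H]2c1c(O[Si](C)(C)C(C)(C)C)cc(O[Si](C)(C)C(C)(C)C)c2c1O[C@H](c1ccc(O[Si](C)(C)C(C)(C)C)c(O[Si](C)(C)C(C)(C)C)c1)[C@H](O)[C@H]2c1c(O[Si](C)(C)C(C)(C)C)cc(O[Si](C)(C)C(C)(C)C)c2c1O[C@H](c1ccc(O[Si](C)(C)C(C)(C)C)c(O[Si](C)(C)C(C)(C)C)c1)[C@H](O)C2 | intermediate
23 | hexadeca-O-TBS epicatechin tetramer: four tetra-O-TBS-epicatechin units, three (4β→8) bonds, 3-OH groups free | CC(C)(C)[Si](C)(C)Oc1cc(O[Si](C)(C)C(C)(C)C)c2c(c1)O[C@H](c1ccc(O[Si](C)(C)C(C)(C)C)c(O[Si](C)(C)C(C)(C)C)c1)[C@H](O)[C@H]2c1c(O[Si](C)(C)C(C)(C)C)cc(O[Si](C)(C)C(C)(C)C)c2c1O[C@H](c1ccc(O[Si](C)(C)C(C)(C)C)c(O[Si](C)(C)C(C)(C)C)c1)[C@H](O)[C@H]2c1c(O[Si](C)(C)C(C)(C)C)cc(O[Si](C)(C)C(C)(C)C)c2c1O[C@H](c1ccc(O[Si](C)(C)C(C)(C)C)c(O[Si](C)(C)C(C)(C)C)c1)[C@H](O)[C@H]2c1c(O[Si](C)(C)C(C)(C)C)cc(O[Si](C)(C)C(C)(C)C)c2c1O[C@H](c1ccc(O[Si](C)(C)C(C)(C)C)c(O[Si](C)(C)C(C)(C)C)c1)[C@H](O)C2 | intermediate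
24 | the target (the cinnamtannin named in the task): epicatechin-(4β→8)-epicatechin-(4β→8)-epicatechin-(4β→8)-epicatechin | Oc1cc(O)c2c(c1)O[C@H](c1ccc(O)c(O)c1)[C@H](O)[C@H]2c1c(O)cc(O)c2c1O[C@H](c1ccc(O)c(O)c1)[C@H](O)[C@H]2c1c(O)cc(O)c2c1O[C@H](c1ccc(O)c(O)c1)[C@H](O)[C@H]2c1c(O)cc(O)c2c1O[C@H](c1ccc(O)c(O)c1)[C@H](O)C2 | target

**Totals**

Total step count: 16. Longest linear sequence: 14 (steps 1, 2, 3, 4, 7, 8, 9, 10, 11, 12, 13, 14, 15, 16).

**Three steps most likely to fail**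

Step 11 (the same reaction recurs in steps 13 and 15, where it is harder). The aryl bromide has two ortho substituents and is electron-rich, so oxidative addition to zerovalent nickel and the crowded bond formation may be slow. Meanwhile epoxide 16 can be lost by deoxygenation, reduction to 17 or rearrangement to the flavan-3-one. Fallback: set out from 16 and the unbrominated nucleophile 17 (step 10 is then skipped) and come back at 19. The epoxide is opened in a Friedel–Crafts sense with Yb(OTf)3 or BF3·OEt2 (cat.) in CH2Cl2 at −78 °C, with 17 in threefold excess. C8 of 17 attacks the C4 cation anti to the 3-oxygen, which gives the same 4β linkage without a radical. The same switch serves steps 13 and 15 with 19 and 21 as nucleophiles, which removes steps 12 and 14. This fallback makes no new compound (F0).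

Step 8. NBS may brominate ring A at C6 or C8 instead of the C3=C4 bond, and epoxide 16 is very acid-labile. Fallback: set out from 14 and come back at 16, at the cost of four more steps. Hydroboration–oxidation of 14 (BH3·THF; then NaBO3·4H2O) adds anti to the aryl group and gives the 2,3-trans alcohol tetra-O-TBS-(2R,3S)-catechin F1. Dess–Martin oxidation gives the flavan-3-one F2. LiBH(s-Bu)3 in THF at −78 °C attacks anti to the 2-aryl group and gives the 2,3-cis alcohol 17. DDQ (1.1 equiv) in wet CH2Cl2 at 0 °C oxidises C4 of 17, and water adds anti to the 3-OH to give the 3,4-trans-diol F3. Cyclodehydration (PPh3, DIAD, THF, 0 °C), with the benzylic C4–O bond as the one that breaks, closes the epoxide 16.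

Step 7. The enantioselective boronate addition has not been shown on a 5,7-bis(silyloxy) acetal with this aryl boronate, and the sense and level of induction are unverified. Fallback: set out from 8 and 12 and come back at 14. A non-enantioselective nickel-catalysed coupling of the acetal with the boronic acid (Ni(cod)2, PPh3, dioxane/t-amyl alcohol, 25 °C) gives the racemic flavene F4. Kinetic resolution follows by epoxidation with (R,R)-(salen)MnCl [salen = N,N′-bis(3,5-di-tert-butylsalicylidene)-1,2-cyclohexanediamine dianion], m-CPBA and N-methylmorpholine N-oxide in CH2Cl2 at −78 °C. The R enantiomer reacts fast, because catalyst and substrate both favour the face anti to its aryl group, and gives the trans-epoxide F5. Unreacted (S)-14 is recovered at about 55–60% conversion.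

**Further compounds**

F0 | step 11 | none | none
F1 | step 8 | (2R,3S)-5,7-bis(TBSO)-2-[3,4-bis(TBSO)phenyl]chroman-3-ol (2,3-trans) | CC(C)(C)[Si](C)(C)Oc1cc(O[Si](C)(C)C(C)(C)C)c2c(c1)O[C@H](c1ccc(O[Si](C)(C)C(C)(C)C)c(O[Si](C)(C)C(C)(C)C)c1)[C@@H](O)C2
F2 | step 8 | (2R)-5,7-bis(TBSO)-2-[3,4-bis(TBSO)phenyl]chroman-3-one | CC(C)(C)[Si](C)(C)Oc1cc(O[Si](C)(C)C(C)(C)C)c2c(c1)O[C@H](c1ccc(O[Si](C)(C)C(C)(C)C)c(O[Si](C)(C)C(C)(C)C)c1)C(=O)C2
F3 | step 8 | (2R,3R,4S)-5,7-bis(TBSO)-2-[3,4-bis(TBSO)phenyl]chroman-3,4-diol (2,3-cis, 3,4-trans) | CC(C)(C)[Si](C)(C)Oc1cc(O[Si](C)(C)C(C)(C)C)c2c(c1)O[C@H](c1ccc(O[Si](C)(C)C(C)(C)C)c(O[Si](C)(C)C(C)(C)C)c1)[C@H](O)[C@H]2O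
F4 | step 7 | racemic 5,7-bis(TBSO)-2-[3,4-bis(TBSO)phenyl]-2H-chromene | CC(C)(C)[Si](C)(C)Oc1cc(O[Si](C)(C)C(C)(C)C)c2c(c1)OC(c1ccc(O[Si](C)(C)C(C)(C)C)c(O[Si](C)(C)C(C)(C)C)c1)C=C2
F5 | step 7 | (2S,3R,4R)-3,4-epoxy-5,7-bis(TBSO)-2-[3,4-bis(TBSO)phenyl]chroman (epoxide trans to the 2-aryl group) | CC(C)(C)[Si](C)(C)Oc1cc(O[Si](C)(C)C(C)(C)C)c2c(c1)O[C@@H](c1ccc(O[Si](C)(C)C(C)(C)C)c(O[Si](C)(C)C(C)(C)C)c1)[C@@H]3O[C@H]23
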